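The readings were generated by integration with made-up constants; scatter was added.

With 1.20 equiv of partner, a flask in which substrate met partner one to one cannot stop with substrate left, yet the cedar run still holds 40 % of its substrate at 8.00 min.

all flasks: substrate 0.25 M

| charge | partner | free catalyst | remark | time |
|---|---|---|---|---|
| cedar | 1.2 equiv | 14 mol% | run made earlier |  |
| alder | 1.2 equiv | 22 mol% | run made earlier |  |
| flask | 1.20 equiv | 10 mol% |  | 6.0 min |

| run | time / min | product / % | substrate / % |
|---|---|---|---|
| cedar | 0.500 | 41 | 51 |
| cedar | 1.33 | 49 | 41 |
| cedar | 2.50 | 53 | 42 |
| cedar | 4.00 | 57 | 39 |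
| cedar | 6.00 | 56 | 41 |
| cedar | 8.00 | 59 | 40 |
| alder | 1.33 | 54 | 33 |
| alder | 2.50 | 61 | 33 |
| alder | 4.00 | 62 | 33 |
| alder | 5.00 | 61 | 32 |
| alder | 6.00 | 58 | 32 |
| alder | 8.00 | 61 | 32 |

(readings scatter by 1.5 percentage points)

- amount of product in percent of the substrate charged, at 20 s, 1.5 min and 6.0 min



I build the flask up in stages, counting the substrate left and not the product made. With the main step alone, substrate plus partner to product, the substrate left is zero and the product 100 per cent, which the runs refute. So I add one process, a supposition because partner is not read: partner is also lost by a path outside the catalyst, and more catalyst claims a larger share of it first. The readings lean that way. From 2.50 min on, the cedar run leaves 40.5 % on average, while from 2.50 min on the alder run, with 22 mol% of free catalyst, leaves less, 32.4 %. Between the two runs, the substrate left drops by 1.01 for each unit of catalyst added, both counted on the substrate charged; this return of the catalyst, the drop in substrate left per unit of catalyst charged, is what I carry. Going down from the 14 mol% of cedar to the 10 mol% of the flask, it puts the substrate left at 44.6 %.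

Then the rest: substrate and product together fall short of 100 per cent, by 3.2 percentage points in cedar and 7 points in alder. I read this as material held on the catalyst, 0.285 for each unit of catalyst charged, again both counted on the substrate charged, so my own product at 6.0 min is 52.6 %.

The forecast gives 29 %, 46 % and 54 %, on the view that “The approach to the plateau looks hyperbolic”; its last value stands above mine.

The flask gives 28.6 %, 49.3 % and 51.9 %, within the forecast's margin.

    catalyst intermediate B ⇌ by-product + catalyst intermediate C (K = 0.130 M, k = 25.0 s⁻¹)
    partner → decomposed reagent (k = 0.0170 s⁻¹)
    catalyst intermediate C ⇌ free catalyst + product (K = 0.150 M, k = 36.0 s⁻¹)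
    substrate + catalyst intermediate A ⇌ catalyst intermediate B (K = 3.80 L mol⁻¹, k = 2.00 L mol⁻¹ s⁻¹)
    partner + free catalyst → catalyst intermediate A (k = 2.00 L mol⁻¹ s⁻¹)

In the flask, partner ran two ways at once: through free catalyst into catalyst intermediate A, a step with 99.6 % of its turnover behind it at 3.00 min, and into decomposed reagent, 0.149 M by then, with partner down to 0.503 % of its charge. Meanwhile substrate joined catalyst intermediate A to form catalyst intermediate B, 92 % of that step done at 1.20 min, and at 6.00 min partner, the limiting reagent despite its excess, stands at 0 % and substrate at 44 %, which against the cedar run reads a return of 0.986 beside the 1.01 carried.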